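The readings were computed on assumed constants, and the scatter is random.

The reciprocal minute is the unit to read this flask in, since a substrate consumed by a step first order in it, with the reagent held steady, loses the same logarithm of c substrate each minute, and on a logarithmic scale of reagent the flask stands midway between two runs already made.

| flask | substrate | reagent in the second phase | protic impurity | remark | time | volume of the second phase over the first |
|---|---|---|---|---|---|---|
| violet | 0.50 M | 0.90 equiv | 0.025 M | run made earlier |  |  |
| amber | 0.50 M | 3.6 equiv | 0.025 M | run made earlier |  |  |
| green | 0.75 M | 1.8 equiv | 0.025 M | run made earlier |  |  |
| flask | 0.50 M | 1.80 equiv | 0.0250 M |  | 3.0 min | 2.0 |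

| run | time / min | target / % |
|---|---|---|
| violet | 0.417 | 2.9 |
| violet | 1.00 | 10.2 |
| violet | 2.00 | 19.5 |
| violet | 3.00 | 27.3 |
| amber | 0.417 | 14.1 |
| amber | 1.00 | 33.8 |
| amber | 2.00 | 55.3 |
| amber | 3.00 | 67.8 |
| green | 0.833 | 21.0 |
| green | 1.50 | 34.9 |
| green | 2.50 | 50.5 |
| green | 3.00 | 55.0 |

(each reading ± 0.5 percentage points)

- in the second phase: reagent in the second phase; everything else is in the first
- charges count per volume of the first phase; a concentration in a rate is the amount of a species over the volume of its own phase; every rate counts per litre of the first phase
- the earlier runs hold the two phases in the same ratio of volumes as the flask asked about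

- noon: doubling the amount of reagent in the second phase, all else as stated
- dusk: doubling the transfer coefficient of the reagent in the second phase, all else as stated

- the target standing at 3.0 min, as a percentage of the substrate charged
- the change that raises the amount of target at 3.0 min, in percent of the substrate charged most ("none" if none brings more than 2 percentage points) (noon / dusk / none)
- amount of target at 3.0 min, in percent of the substrate charged, after dusk

Take first the main step by itself, with the reagent held steady, so that each run has a pseudo-first-order constant: the logarithm of c substrate charged over c substrate left, divided by the time. The violet run gives 0.108 min⁻¹ at 1.00 min and 0.106 min⁻¹ at 3.00 min, and the amber run gives 0.378 min⁻¹ at 3.00 min. The flask holds twice the violet charge of reagent and half the amber one, so a constant proportional to reagent gives 47.1% from violet but 43.3% from amber.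

Now add the crossing between the phases, which shows as an early delay: the first violet reading gives 0.0706 min⁻¹, lower than its later constant. Apart from that delay, the readings put the amber constant at 3.57 times the violet one for a charge 4.00 times larger, so the constant read at 3.00 min rises less than the charge. Taking the symmetric point as zero of the scale, the flask's constant K is the geometric mean of the two runs, 0.200 min⁻¹, and both readings stand at the asked time, so any delay they hold is inside K.

Last comes the protic impurity, at most 2.78% of the flask's reagent if taken one for one; violet and amber carry the same 0.025 M, so K already holds it. This reckoning gives 45.2%. Noon is the amber run itself, at 67.8%, a gain of 23 percentage points. The reckoning puts no number on dusk.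

The forecast says 45% (range 42% to 48%), noon as the best change, and 49% after dusk (range 45% to 57%), holding that “First-order substrate behaviour means the process is mainly kinetic, with modest transfer resistance”.

The simulation gives 45.8%, with noon best at 22 points against 2.2 points for dusk, which ends at 47.9%; each stands within the forecast's tolerance.

    reagent in the reaction phase ⇌ reagent in the second phase, rate k1*([reagent in the reaction phase] - [reagent in the second phase]/K1) per volume of the first phase (partition coefficient = 1.56, kL = 0.0626 s⁻¹)
    substrate + reagent in the reaction phase → target (k = 0.0269 M⁻¹ s⁻¹)
    reagent in the reaction phase + protic impurity → quenched reagent (k = 0.0784 M⁻¹ s⁻¹)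
    2 reagent in the reaction phase → homo dimer (k = 0.0284 M⁻¹ s⁻¹)

The result reads back as a constant of 0.204 min⁻¹, beside K at 0.200 min⁻¹. The neighbouring flask is this same charge read at 8.0 min, where K gives 79.8% of target, while that flask stands at 70.7%. Its constant, read the same way, is 0.153 min⁻¹, lower than K. Over those minutes c reagent in the reaction phase went from 0.103 M at 3.00 min to 0.0572 M at 8.00 min.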